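A substrate curve that goes flat is easily taken for an equilibrium, and these runs go flat.

| setting | delta | eta | gamma | flask |
|---|---|---|---|---|
| left-handed substrate | 0.020 M | 0.020 M | 0.030 M | 0.020 M |
| right-handed substrate | 0.020 M | 0.020 M | 0.030 M | 0.020 M |
| gas | 9.6 mM (held) | 9.6 mM (held) | 9.6 mM (held) | 9.6 mM (held) |
| free catalyst | 0.065 mM | 0.26 mM | 0.13 mM | 0.13 mM |
| remark | run made earlier | run made earlier | run made earlier |  |
| time |  |  |  | 80 min |

| run | time / min | left-handed substrate / % | right-handed substrate / % |
|---|---|---|---|
| delta | 8.00 | 49.3 | 49.0 |
| delta | 12.0 | 48.9 | 49.2 |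
| delta | 20.0 | 48.2 | 48.4 |
| delta | 40.0 | 47.4 | 47.9 |
| delta | 60.0 | 48.8 | 48.4 |
| delta | 90.0 | 48.0 | 47.6 |
| eta | 8.00 | 45.6 | 46.8 |
| eta | 12.0 | 45.3 | 45.1 |
| eta | 20.0 | 44.3 | 44.2 |
| eta | 40.0 | 43.3 | 43.3 |
| eta | 60.0 | 43.6 | 43.3 |
| eta | 90.0 | 43.2 | 43.3 |
| gamma | 20.0 | 47.4 | 47.1 |
| gamma | 40.0 | 46.9 | 46.9 |
| gamma | 60.0 | 46.3 | 46.2 |
| gamma | 80.0 | 46.4 | 46.8 |
| gamma | 90.0 | 46.4 | 46.8 |

(scatter of a reading: 0.3 percentage points)

- free catalyst is single-handed; left-handed substrate and right-handed substrate are mirror images of each other, charged as a racemate, each of them at the stated concentration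
- the numbers in the tables scatter with a standard deviation of 0.3 percentage points
- at the start none of the gas is in solution
- an excess is below zero if the other one leads

- part of the left-handed substrate and right-handed substrate charged together that has reacted at 80 min
- excess of left-handed product over right-handed product in the product at 80 min
- excess of right-handed substrate over left-handed substrate among what is left of the two at 80 min

Over the last 3 readings of each run, the delta run stands at 3.97% reacted and the eta run at 13.3%. The eta run thus reacts more than the delta run from the same substrate charge, so I count turnovers. The eta run makes 20.5 products per free catalyst charged, and this count, the turnover number, is what I carry; the delta run reads 24.4 from its smaller conversion. The flask has the substrate charge of the delta and eta runs, so I multiply the count by c(free catalyst) and divide by c(left-handed substrate) + c(right-handed substrate), which gives 6.67% reacted at 80 min.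

The forecast, reckoned another way, gives 7% reacted, an excess of left-handed product of 0.5% and an excess of right-handed substrate of 0.04%, with the words: “The catalyst therefore shows no detectable selectivity”.

The flask gives 6.90% reacted, an excess of left-handed product of 18.8% and an excess of right-handed substrate of 0%.

    free catalyst + left-handed substrate ⇌ catalyst intermediate A (K = 93.5 /M, k = 2500 /M/min)
    free catalyst + right-handed substrate ⇌ catalyst intermediate B (K = 150 /M, k = 50300 /M/min)
    reagent + catalyst intermediate A → free catalyst + left-handed product (k = 711 /M/min)
    reagent + catalyst intermediate B → free catalyst + right-handed product (k = 254 /M/min)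
    left-handed substrate ⇌ right-handed substrate (k = 0.132 /min)
    gas ⇌ reagent, rate k6*(csat - [reagent]) (kL = 0.295 /min)
    reagent + free catalyst → spent catalyst (k = 84.9 /M/min)

The flask's conversion is 21.2 turnovers, beside my 20.5, with spent catalyst at >99.9% of the catalyst charged. The forecast parts from the flask on the product: the flask's substrates stand equal, yet left-handed product reaches 4.10% against 2.80% right-handed, and left-handed substrate has a half-life of 5.3 min by its forward step to right-handed substrate alone, shorter than 80 min. A neighbour flask charged with 5.2 × 10⁻⁵ M of free catalyst, all else held, should by 20.5 turnovers reach 2.67% reacted; it reaches 2.82%, with an excess of left-handed product of 18.7%.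

The data come from a simulation for substances that don't exist, noise included.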